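**Plan**
1. Retrosynthesis: the side-chain ester C1'–O–C(=O) bond is cut first, then the three O–allyl bonds that mask the quinone of ring B and the C8 phenol, then C1'–O back to C1'–B, then the C2–C1' bond between ring B and the side chain, and last C2–B back to C2–Br.
2. Feature used: C1', the only stereocentre, is a secondary carbinol carbon bonded to the aryl carbon C2 of ring B, to oxygen and to the CH2 of a prenyl unit. This aryl–CH(O)–alkyl pattern is what a lithiated alkyl carbamate and an aryl boronic ester assemble.
3. Forward: no ring is built. Both rings come from naphthazarin, which is mono-methylated, brominated at C2 and reductively allylated to a bromide that is turned into the aryl pinacol boronate.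
4. The six-carbon chain, as its diisopropylcarbamate, is joined to C2 by lithiation–borylation. C–B oxidation, deallylation with oxidation to the quinone, and esterification with 3-methylbut-2-enoic acid complete the route.
5. Stereochemistry: (+)-sparteine-directed deprotonation, retention on boron capture, inversion in the 1,2-shift and retention in the C–B oxidation set (S)-C1'; no later step breaks a bond to C1'.

Key step: step 6

Assumption: dehydrobromination of the dibromide of naphthazarin monomethyl ether is taken to follow the juglone pattern, leaving bromine beside the carbonyl that is hydrogen-bonded to the free peri hydroxyl; the position should be confirmed on compound 4 before going on.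

**Step 1**
Reactants: 1 naphthazarin (5,8-dihydroxy-1,4-naphthoquinone)
Product: 2 5-hydroxy-8-methoxy-1,4-naphthoquinone
Conditions: MeI (1.2 equiv), Ag2O, CHCl3, rt, dark
Reagents that add atoms: iodomethane, CI
Why: Ag2O-promoted Williamson-type O-methylation of one of the two equivalent hydrogen-bonded peri hydroxyls should stop largely at the mono-ether when MeI is limiting, since unreacted 1 and the dimethyl ether are easily separated and 1 can be recycled.

**Step 2**
Reactants: 2 5-hydroxy-8-methoxy-1,4-naphthoquinone
Product: 4 2-bromo-8-hydroxy-5-methoxy-1,4-naphthoquinone, via quinone dibromide 3 (not isolated)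
Conditions: Br2, AcOH, rt; then EtOH, reflux
Reagents that add atoms: bromine, BrBr
Why: Electrophilic addition of bromine to the quinone C2=C3 bond followed by dehydrobromination (addition–elimination) should leave bromine at C2, because enolisation of dibromide 3 is easier toward C1=O, which is activated by the hydrogen bond from the C8 hydroxyl, than toward C4=O, which receives electron density from the C5 methoxy group, the same outcome as in the bromination of juglone.

**Step 3**
Reactants: 4 2-bromo-8-hydroxy-5-methoxy-1,4-naphthoquinone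
Product: 6 1,4,8-tris(allyloxy)-2-bromo-5-methoxynaphthalene, via bromonaphthalenetriol 5 (not isolated)
Conditions: Na2S2O4, THF/H2O, rt; then allyl bromide, K2CO3, DMF, 40 °C (argon)
Reagents that add atoms: allyl bromide, C=CCBr
Why: Dithionite reduction of the quinone and threefold Williamson O-allylation of the resulting naphtholates in a dipolar aprotic solvent (reductive alkylation) should fix the naphthalene oxidation level with three ethers that survive organolithium reagents and can later be removed together under neutral conditions.

**Step 4**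
Reactants: 6 1,4,8-tris(allyloxy)-2-bromo-5-methoxynaphthalene
Product: 8 2-[1,4,8-tris(allyloxy)-5-methoxynaphthalen-2-yl]-4,4,5,5-tetramethyl-1,3,2-dioxaborolane, via aryllithium 7 (not isolated)
Conditions: n-BuLi, THF, −78 °C; then i-PrOBpin, −78 °C to rt; aq. NH4Cl
Reagents that add atoms: 2-isopropoxy-4,4,5,5-tetramethyl-1,3,2-dioxaborolane, CC(C)OB1OC(C)(C)C(C)(C)O1
Why: Bromine–lithium exchange at −78 °C is much faster than attack of n-BuLi on the allyl ethers, and borylation of aryllithium 7 by the isopropoxy boronate before warming should forestall its addition across the neighbouring allyl group.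

**Step 5**
Reactants: 9 4-methylpent-3-en-1-ol; 10 N,N-diisopropylcarbamoyl chloride
Product: 11 4-methylpent-3-en-1-yl N,N-diisopropylcarbamate
Conditions: Et3N, CH2Cl2, reflux
Reagents that add atoms: none
Why: Carbamoylation of the primary alcohol (nucleophilic acyl substitution) installs the diisopropylcarbamate that later directs the lithiation and serves as the leaving group.

**Step 6**
Reactants: 11 4-methylpent-3-en-1-yl N,N-diisopropylcarbamate; 8 2-[1,4,8-tris(allyloxy)-5-methoxynaphthalen-2-yl]-4,4,5,5-tetramethyl-1,3,2-dioxaborolane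
Product: 14 2-[(1S)-1-[1,4,8-tris(allyloxy)-5-methoxynaphthalen-2-yl]-4-methylpent-3-en-1-yl]-4,4,5,5-tetramethyl-1,3,2-dioxaborolane, via lithiated carbamate 12 (not isolated), via boronate complex 13 (not isolated)
Conditions: 11 (1.3 equiv), s-BuLi (1.2 equiv), (+)-sparteine (1.3 equiv), Et2O, −78 °C; then 8 (1.0 equiv), −78 °C; then reflux; aq. NH4Cl
Reagents that add atoms: none
Why: s-BuLi complexed by (+)-sparteine removes one of the two enantiotopic protons next to the carbamate oxygen of 11 (the carbonyl oxygen holds the base close, so this outruns removal of the allylic C2' protons) and should give the configurationally stable (R)-organolithium 12. Boron of 8 captures 12 with retention to give boronate complex 13, and on warming the electron-rich naphthyl group shifts from boron to carbon anti to the departing carbamate, inverting C1' and forming the C2–C1' bond. The closest known reaction type is the lithiation–borylation homologation of aryl pinacol boronates with sparteine-lithiated primary alkyl carbamates, a stereospecific 1,2-metallate rearrangement; no ring is closed. The new stereocentre C1' is controlled by the enantiomer of the diamine: with (+)-sparteine the retention–inversion sequence should place boron so that oxidation with retention gives the (S)-carbinol. The step needs the carbenoid to meet boron before it decomposes and the aryl group rather than a pinacol oxygen to migrate; the open C3 side of the boronate, the low temperature of complex formation and the high migratory aptitude of an alkoxy-substituted aryl group should secure this, and because 11 is in slight excess over s-BuLi no free base is left to attack the allyl ethers.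

**Step 7**
Reactants: 14 2-[(1S)-1-[1,4,8-tris(allyloxy)-5-methoxynaphthalen-2-yl]-4-methylpent-3-en-1-yl]-4,4,5,5-tetramethyl-1,3,2-dioxaborolane
Product: 15 (1S)-1-[1,4,8-tris(allyloxy)-5-methoxynaphthalen-2-yl]-4-methylpent-3-en-1-ol
Conditions: H2O2 (30% aq.), NaOH (2 M aq.), THF, 0 °C to rt
Reagents that add atoms: hydrogen peroxide, OO
Why: Alkaline hydrogen peroxide oxidation of the carbon–boron bond proceeds by 1,2-shift of C1' from boron to oxygen with retention, so the (S)-boronate should give the (S)-carbinol, and neither the electron-rich alkenes nor the allyl ethers react with the hydroperoxide anion.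

**Step 8**
Reactants: 15 (1S)-1-[1,4,8-tris(allyloxy)-5-methoxynaphthalen-2-yl]-4-methylpent-3-en-1-ol
Product: 17 8-hydroxy-2-[(1S)-1-hydroxy-4-methylpent-3-en-1-yl]-5-methoxy-1,4-naphthoquinone, via naphthalenetriol 16 (not isolated)
Conditions: Pd(PPh3)4 (cat.), morpholine, degassed THF, rt; cold aq. citric acid wash (argon); then Ag2O, MgSO4, Et2O, rt
Reagents that add atoms: none
Why: Tsuji–Trost-type allyl transfer from the three aryl ethers to morpholine through π-allyl palladium complexes frees triol 16, and Ag2O dehydrogenation of its hydroquinone ring then gives the quinone in ring B only, because ring A holds a methyl ether and a single hydroxyl and cannot become a quinone without losing carbon; C1' is not involved.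

**Step 9**
Reactants: 17 8-hydroxy-2-[(1S)-1-hydroxy-4-methylpent-3-en-1-yl]-5-methoxy-1,4-naphthoquinone; 18 3-methylbut-2-enoic acid
Product: 19 (1S)-1-(8-hydroxy-5-methoxy-1,4-dioxo-1,4-dihydronaphthalen-2-yl)-4-methylpent-3-en-1-yl 3-methylbut-2-enoate
Conditions: DCC, DMAP (cat.), CH2Cl2, 0 °C to rt
Reagents that add atoms: none
Why: Steglich esterification should acylate only the side-chain secondary alcohol, since the C8 hydroxyl is tied up in a hydrogen bond to C1=O and is a poor nucleophile, and as no bond to C1' is broken the (S) configuration is kept.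

**Compound list**
1 | naphthazarin (5,8-dihydroxy-1,4-naphthoquinone) | O=C1C=CC(=O)c2c(O)ccc(O)c12 | starting material
2 | 5-hydroxy-8-methoxy-1,4-naphthoquinone | COc1ccc(O)c2c1C(=O)C=CC2=O | intermediate
3 | 2,3-dibromo-5-hydroxy-8-methoxy-2,3-dihydro-1,4-naphthoquinone (mixture of stereoisomers, centres lost on elimination) | COc1ccc(O)c2c1C(=O)C(Br)C(Br)C2=O | intermediate
4 | 2-bromo-8-hydroxy-5-methoxy-1,4-naphthoquinone | COc1ccc(O)c2c1C(=O)C=C(Br)C2=O | intermediate
5 | 2-bromo-5-methoxynaphthalene-1,4,8-triol | COc1ccc(O)c2c(O)c(Br)cc(O)c12 | intermediate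
6 | 1,4,8-tris(allyloxy)-2-bromo-5-methoxynaphthalene | COc1ccc(OCC=C)c2c(OCC=C)c(Br)cc(OCC=C)c12 | intermediate
7 | [1,4,8-tris(allyloxy)-5-methoxynaphthalen-2-yl]lithium | COc1ccc(OCC=C)c2c(OCC=C)c([Li])cc(OCC=C)c12 | intermediate
8 | 2-[1,4,8-tris(allyloxy)-5-methoxynaphthalen-2-yl]-4,4,5,5-tetramethyl-1,3,2-dioxaborolane | COc1ccc(OCC=C)c2c(OCC=C)c(B3OC(C)(C)C(C)(C)O3)cc(OCC=C)c12 | intermediate
9 | 4-methylpent-3-en-1-ol | CC(C)=CCCO | starting material
10 | N,N-diisopropylcarbamoyl chloride | CC(C)N(C(C)C)C(Cl)=O | starting material
11 | 4-methylpent-3-en-1-yl N,N-diisopropylcarbamate | CC(C)=CCCOC(=O)N(C(C)C)C(C)C | intermediate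
12 | (1R)-1-lithio-4-methylpent-3-en-1-yl N,N-diisopropylcarbamate, as its (+)-sparteine complex (diamine not drawn) | CC(C)=CC[C@H](OC(=O)N(C(C)C)C(C)C)[Li] | intermediate
13 | lithium boronate complex of 8 with the (1R)-1-(diisopropylcarbamoyloxy)-4-methylpent-3-en-1-yl group on boron | [Li+].CC(C)=CC[C@H](OC(=O)N(C(C)C)C(C)C)[B-]3(OC(C)(C)C(C)(C)O3)c1cc(OCC=C)c2c(OC)ccc(OCC=C)c2c1OCC=C | intermediate
14 | 2-[(1S)-1-[1,4,8-tris(allyloxy)-5-methoxynaphthalen-2-yl]-4-methylpent-3-en-1-yl]-4,4,5,5-tetramethyl-1,3,2-dioxaborolane | COc1ccc(OCC=C)c2c(OCC=C)c(cc(OCC=C)c12)[C@H](CC=C(C)C)B1OC(C)(C)C(C)(C)O1 | intermediate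
15 | (1S)-1-[1,4,8-tris(allyloxy)-5-methoxynaphthalen-2-yl]-4-methylpent-3-en-1-ol | COc1ccc(OCC=C)c2c(OCC=C)c(cc(OCC=C)c12)[C@H](CC=C(C)C)O | intermediate
16 | 2-[(1S)-1-hydroxy-4-methylpent-3-en-1-yl]-5-methoxynaphthalene-1,4,8-triol | COc1ccc(O)c2c(O)c(cc(O)c12)[C@H](CC=C(C)C)O | intermediate
17 | 8-hydroxy-2-[(1S)-1-hydroxy-4-methylpent-3-en-1-yl]-5-methoxy-1,4-naphthoquinone | COc1ccc(O)c2c1C(=O)C=C([C@H](CC=C(C)C)O)C2=O | intermediate
18 | 3-methylbut-2-enoic acid | CC(C)=CC(=O)O | starting material
19 | (1S)-1-(8-hydroxy-5-methoxy-1,4-dioxo-1,4-dihydronaphthalen-2-yl)-4-methylpent-3-en-1-yl 3-methylbut-2-enoate | COc1ccc(O)c2c1C(=O)C=C([C@H](CC=C(C)C)OC(=O)C=C(C)C)C2=O | target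

**Step count**
Total steps: 9. Longest linear sequence: 8 (steps 1–4 and 6–9); the carbamate branch is one step.

**Steps most likely to fail**

Step 6. Capture of the carbenoid by the ortho-substituted boronate may be slow or reversible, or the 1,2-shift may lag so that the complex falls back to its components; either process would lower conversion and erode enantiopurity. Fallback, setting out from bromide 6 and returning at carbinol 15: 6 is lithiated as in step 4 to aryllithium 7 and acylated with N-methoxy-N,4-dimethylpent-3-enamide F1 (from commercial 4-methylpent-3-enoic acid, N,O-dimethylhydroxylamine hydrochloride and a carbodiimide) to give 1-[1,4,8-tris(allyloxy)-5-methoxynaphthalen-2-yl]-4-methylpent-3-en-1-one F2. Corey–Bakshi–Shibata reduction of F2 with the (R)-configured 2-methyl-oxazaborolidine and BH3·SMe2 should, with the aryl group as the large substituent, give (S)-15, which continues at step 8.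

Step 2. Loss of HBr in the opposite direction, or electrophilic bromination of ring A, would give regioisomeric bromides that lead to the wrong placement of the methoxy group. Fallback, setting out from naphthazarin 1 and returning at bromide 6:
- Naphthazarin 1 is mono-acetylated (Ac2O, one equivalent, pyridine) to 5-acetoxy-8-hydroxy-1,4-naphthoquinone F3, in which the free hydroxyl and the ester both steer bromine to the same carbon.
- Bromine in AcOH gives 5-acetoxy-2,3-dibromo-8-hydroxy-2,3-dihydro-1,4-naphthoquinone F4, and sodium acetate removes HBr to leave 5-acetoxy-2-bromo-8-hydroxy-1,4-naphthoquinone F5.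
- The hydroxyl is allylated (allyl bromide, Ag2O) to 5-acetoxy-8-(allyloxy)-2-bromo-1,4-naphthoquinone F6.
- Acid-catalysed methanolysis removes the acetate to give 8-(allyloxy)-2-bromo-5-hydroxy-1,4-naphthoquinone F7, which is methylated (MeI, Ag2O) to 8-(allyloxy)-2-bromo-5-methoxy-1,4-naphthoquinone F8.
- Dithionite reduction to 8-(allyloxy)-2-bromo-5-methoxynaphthalene-1,4-diol F9 and double O-allylation (allyl bromide, K2CO3, DMF) then give 6.

Step 8. The π-allyl fragment may return to a ring carbon of the electron-rich naphthoxide (C-allylation), the hindered C1 ether may cleave incompletely, or the amine may add to the quinone if oxygen enters before it is washed out. Fallback, setting out from 15 and returning at triol 16: the three allyl ethers are isomerised with [Ir(cod)(PMePh2)2]PF6 (activated with H2, THF, rt) to (1S)-1-{5-methoxy-1,4,8-tris[(E)-prop-1-enyloxy]naphthalen-2-yl}-4-methylpent-3-en-1-ol F10. The enol ethers are then hydrolysed with dilute HCl in aqueous acetone at 0 °C under argon to give 16, which is oxidised with Ag2O as in step 8.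

**Further compounds**
F1 | step 6 | N-methoxy-N,4-dimethylpent-3-enamide | CC(C)=CCC(=O)N(C)OC
F2 | step 6 | 1-[1,4,8-tris(allyloxy)-5-methoxynaphthalen-2-yl]-4-methylpent-3-en-1-one | COc1ccc(OCC=C)c2c(OCC=C)c(cc(OCC=C)c12)C(=O)CC=C(C)C
F3 | step 2 | 5-acetoxy-8-hydroxy-1,4-naphthoquinone | CC(=O)Oc1ccc(O)c2c1C(=O)C=CC2=O
F4 | step 2 | 5-acetoxy-2,3-dibromo-8-hydroxy-2,3-dihydro-1,4-naphthoquinone | CC(=O)Oc1ccc(O)c2c1C(=O)C(Br)C(Br)C2=O
F5 | step 2 | 5-acetoxy-2-bromo-8-hydroxy-1,4-naphthoquinone | CC(=O)Oc1ccc(O)c2c1C(=O)C=C(Br)C2=O
F6 | step 2 | 5-acetoxy-8-(allyloxy)-2-bromo-1,4-naphthoquinone | CC(=O)Oc1ccc(OCC=C)c2c1C(=O)C=C(Br)C2=O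
F7 | step 2 | 8-(allyloxy)-2-bromo-5-hydroxy-1,4-naphthoquinone | Oc1ccc(OCC=C)c2c1C(=O)C=C(Br)C2=O
F8 | step 2 | 8-(allyloxy)-2-bromo-5-methoxy-1,4-naphthoquinone | COc1ccc(OCC=C)c2c1C(=O)C=C(Br)C2=O
F9 | step 2 | 8-(allyloxy)-2-bromo-5-methoxynaphthalene-1,4-diol | COc1ccc(OCC=C)c2c(O)c(Br)cc(O)c12
F10 | step 8 | (1S)-1-{5-methoxy-1,4,8-tris[(E)-prop-1-enyloxy]naphthalen-2-yl}-4-methylpent-3-en-1-ol | COc1ccc(O/C=C/C)c2c(O/C=C/C)c(cc(O/C=C/C)c12)[C@H](CC=C(C)C)O
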